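**Retrosynthetic overview**

- Ring positions follow furan-2(5H)-one numbering: O1, C2 (carbonyl), C3 (methyl-bearing), C4 (chain-bearing), C5 (methylene). The enabling feature is that the methyl carbon on C3, C3 itself and C4 form a masked terminal allene (CH2=C=CH–chain), so target 13 is the endocyclic isomer of α-methylene-γ-butyrolactone 12.
- Lactone 12 comes from allene 8, CO2 and formaldehyde in one operation on zerovalent nickel. CO2 adds to the central allene carbon (C2–C3 bond), formaldehyde adds to the substituted terminus (C4–C5 bond), and lactonisation (O1–C2) closes the only ring of the molecule.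
- Allene 8 comes from terminal alkyne 5 by Crabbé homologation and acetylation. The acetate of the target serves as the protecting group.
- Alkyne 5 comes from pentadec-1-yne 1 and (S)-propylene oxide 2. Epoxide opening supplies the (S) carbinol and an alkyne zipper moves the triple bond to the chain end.

Key step: step 5

Remark: C4 of lactone 12 is expected as both epimers. This is harmless because step 6 makes that carbon trigonal. Ni(cod)2 is used in stoichiometric amount in step 5.

**Route**

Step 1
Reactants: 1 pentadec-1-yne; 2 (S)-2-methyloxirane
Product: 4 (2S)-octadec-4-yn-2-ol, via lithium pentadec-1-yn-1-ide 3 (not isolated)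
Conditions: n-BuLi, THF, −78 °C; then DMPU, 2, −78 °C → rt; H2O
Reagents that add atoms: none
Why: Alkynylation of a terminal epoxide: the lithium acetylide opens the oxirane by SN2 attack at the unsubstituted CH2, so the C–O stereocentre of 2 is carried unchanged into C2 of 4 as (S).

Step 2
Reactants: 4 (2S)-octadec-4-yn-2-ol
Product: 5 (2S)-octadec-17-yn-2-ol
Conditions: KH, H2N(CH2)3NH2, rt (gives KNH(CH2)3NH2); then 4, 0 °C → rt; H2O
Reagents that add atoms: none
Why: Alkyne zipper reaction: KNH(CH2)3NH2 should move the triple bond along the chain by propargyl/allenyl prototropic shifts until the terminal potassium acetylide forms irreversibly, while the C2 potassium alkoxide blocks migration toward C1 and protects the carbinol C–H, so the (S) centre should be retained.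

Step 3
Reactants: 5 (2S)-octadec-17-yn-2-ol
Product: 7 (2S)-nonadeca-17,18-dien-2-ol, via propargylic amine 6 (not isolated)
Conditions: (CH2O)n, CuI (0.5 equiv), Cy2NH, dioxane, reflux
Reagents that add atoms: formaldehyde (as paraformaldehyde), C=O
Why: Crabbé homologation: CuI-mediated Mannich coupling of the terminal alkyne, formaldehyde and Cy2NH gives propargylic amine 6, which should undergo copper-assisted 1,5-hydride transfer and elimination to the terminal allene, a process that tolerates the free secondary alcohol.

Step 4
Reactants: 7 (2S)-nonadeca-17,18-dien-2-ol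
Product: 8 (2S)-nonadeca-17,18-dien-2-yl acetate
Conditions: Ac2O, pyridine, DMAP (cat.), CH2Cl2, 0 °C → rt
Reagents that add atoms: acetic anhydride, CC(=O)OC(C)=O
Why: DMAP-catalysed O-acetylation of the secondary alcohol with retention at C2, since the C–O bond is not broken; the allene is inert.

Step 5
Reactants: 8 (2S)-nonadeca-17,18-dien-2-yl acetate
Product: 12 (2S)-16-(4-methylidene-5-oxooxolan-3-yl)hexadecan-2-yl acetate (both epimers at oxolane C3), via nickelalactone 9 (not isolated), via nickel alkoxide carboxylate 10 (not isolated), via hydroxy acid 11 (not isolated)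
Conditions: Ni(cod)2 (1.1 equiv), DBU (2.2 equiv), CO2 (1 atm), THF, 0 °C; then monomeric CH2O in THF, 0 °C → rt; aq. HCl; then TsOH·H2O (cat.), CH2Cl2, rt
Reagents that add atoms: carbon dioxide, O=C=O; formaldehyde, C=O
Why: Zerovalent nickel ligated by DBU binds the unsubstituted terminal C=C of the allene together with CO2, and oxidative cyclisation forms the C2–C3 bond at the central allene carbon to give nickelalactone 9, a chelated σ-allyl complex of divalent nickel bound at the former CH2 terminus; formaldehyde then coordinates to nickel and is allylated at the alkyl-substituted allyl terminus through a six-membered SE2' transition state, which forms the C4–C5 bond and leaves the exocyclic methylene in 10. The closest known reaction type is the nickel-mediated sequential addition of CO2 and an aldehyde to a terminal allene (three-component carboxylative allylation), here with formaldehyde as the aldehyde. Protonation gives γ-hydroxy acid 11, and the only ring, the γ-lactone, closes by 5-exo-trig acyl substitution of the primary hydroxyl on the carboxylic acid under acid catalysis. The new stereocentre at C4 of the lactone forms without control relative to the remote carbinol centre, which does not matter because step 6 makes this carbon trigonal. The step needs regioselectivity (CO2 to the central carbon, CH2O to the substituted terminus), and the allene itself secures it: only carboxylation at the central carbon gives an allyl-stabilised nickel–carbon bond, and allyl transfer from the primary Ni–CH2 σ-allyl form proceeds with allylic transposition. The acetate should be inert to Ni(cod)2, DBU and CO2 at 0 °C, and the remote (S) centre is untouched.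

Step 6
Reactants: 12 (2S)-16-(4-methylidene-5-oxooxolan-3-yl)hexadecan-2-yl acetate
Product: 13 (2S)-16-(4-methyl-5-oxo-2,5-dihydrofuran-3-yl)hexadecan-2-yl acetate
Conditions: RhCl3·3H2O (5 mol %), EtOH/CHCl3, 70 °C
Reagents that add atoms: none
Why: Rhodium-hydride-catalysed alkene isomerisation (hydrometalation of the exocyclic methylene, then β-hydride elimination of the C4 hydrogen) should move the double bond into the ring to give the tetrasubstituted conjugated butenolide, the thermodynamic isomer, which erases the uncontrolled C4 centre and leaves the acetate and its (S) centre alone.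

**Compound list**

1 | pentadec-1-yne | C#CCCCCCCCCCCCCC | starting material
2 | (S)-2-methyloxirane ((S)-propylene oxide) | C[C@H]1CO1 | starting material
3 | lithium pentadec-1-yn-1-ide (not isolated) | [Li+].[C-]#CCCCCCCCCCCCCC | intermediate
4 | (2S)-octadec-4-yn-2-ol | C[C@H](O)CC#CCCCCCCCCCCCCC | intermediate
5 | (2S)-octadec-17-yn-2-ol | C[C@H](O)CCCCCCCCCCCCCCC#C | intermediate
6 | (2S)-19-(dicyclohexylamino)nonadec-17-yn-2-ol (not isolated) | C[C@H](O)CCCCCCCCCCCCCCC#CCN(C1CCCCC1)C1CCCCC1 | intermediate
7 | (2S)-nonadeca-17,18-dien-2-ol | C[C@H](O)CCCCCCCCCCCCCCC=C=C | intermediate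
8 | (2S)-nonadeca-17,18-dien-2-yl acetate | CC(=O)O[C@@H](C)CCCCCCCCCCCCCCC=C=C | intermediate
9 | five-membered nickelalactone Ni[CH2–C(=CH–R)–C(=O)–O] of divalent nickel, R = (15S)-15-acetoxyhexadecyl (not isolated; DBU ligands on nickel not drawn) | CC(=O)O[C@@H](C)CCCCCCCCCCCCCCC=C1C[Ni]OC1=O | intermediate
10 | seven-membered nickel alkoxide carboxylate Ni[O–CH2–CH(R)–C(=CH2)–C(=O)–O] of divalent nickel, R as in 9 (not isolated; DBU ligands not drawn) | CC(=O)O[C@@H](C)CCCCCCCCCCCCCCC1CO[Ni]OC(=O)C1=C | intermediate
11 | (18S)-18-acetoxy-3-(hydroxymethyl)-2-methylidenenonadecanoic acid (not isolated; both C3 epimers) | CC(=O)O[C@@H](C)CCCCCCCCCCCCCCC(CO)C(=C)C(=O)O | intermediate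
12 | (2S)-16-(4-methylidene-5-oxooxolan-3-yl)hexadecan-2-yl acetate (both epimers at oxolane C3) | CC(=O)O[C@@H](C)CCCCCCCCCCCCCCC1COC(=O)C1=C | intermediate
13 | (2S)-16-(4-methyl-5-oxo-2,5-dihydrofuran-3-yl)hexadecan-2-yl acetate | CC(=O)O[C@@H](C)CCCCCCCCCCCCCCC1=C(C)C(=O)OC1 | target

**Count and risks**

Total step count: 6. Longest linear sequence: 6 steps (from pentadec-1-yne 1).

The three steps most likely to fail, in order of risk:

First, step 5. The allyl transfer to formaldehyde may take place at the unsubstituted allyl terminus, or allene oligomerisation on nickel and polymerisation of formaldehyde may outrun the three-component coupling. The fallback sets out from 5 and comes back at 13, building the ring by olefination at C3=C4 instead. Acetylation of 5 (Ac2O, pyridine) gives (2S)-octadec-17-yn-2-yl acetate F1. Gold-catalysed oxidation of its terminal alkyne with 8-methylquinoline N-oxide in the presence of 2-(diethoxyphosphoryl)propanoic acid (Ph3PAuNTf2, 1,2-dichloroethane) traps the α-oxo gold carbene as (17S)-17-acetoxy-2-oxooctadecyl 2-(diethoxyphosphoryl)propanoate F2. Intramolecular Horner–Wadsworth–Emmons olefination (LiCl, DBU, MeCN) then closes the furanone and gives 13 directly.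

Second, step 6. The double bond may migrate incompletely into the ring, or the warm, slightly acidic ethanol may begin to solvolyse the acetate. The fallback sets out from 12 and comes back at 13 by reduction and re-oxidation instead of isomerisation. Conjugate reduction of the exocyclic enoate with LiBH(s-Bu)3 (THF, −78 °C) gives the lithium enolate of the α-methyl lactone F3. It is trapped in the same flask with PhSeBr on the face opposite the C4 chain to give (2S)-16-[4-methyl-5-oxo-4-(phenylselanyl)oxolan-3-yl]hexadecan-2-yl acetate F4. H2O2 (pyridine, CH2Cl2, 0 °C) oxidises it to the selenoxide F5, whose syn-elimination toward the cis C4 hydrogen gives 13.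

Third, step 2. The triple bond must travel thirteen positions, and the migration may stall at internal alkynes or the strong base may erode material and optical purity. The fallback sets out from 2 and comes back at 5 with the alkyne terminal from the start, so that 1 and steps 1 and 2 are not needed. 1-(Trimethylsilyl)propyne is deprotonated with n-BuLi (THF, −78 °C) to 3-lithio-1-(trimethylsilyl)propyne F6 and alkylated with an excess of 1,12-dibromododecane to (15-bromopentadec-1-yn-1-yl)trimethylsilane F7. Mg in THF converts this into [15-(trimethylsilyl)pentadec-14-yn-1-yl]magnesium bromide F8, which opens 2 at CH2 under CuI catalysis to give (2S)-18-(trimethylsilyl)octadec-17-yn-2-ol F9. K2CO3 in MeOH removes the silyl group and gives 5.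

**Further compounds**

F1 | step 5 | (2S)-octadec-17-yn-2-yl acetate | CC(=O)O[C@@H](C)CCCCCCCCCCCCCCC#C
F2 | step 5 | (17S)-17-acetoxy-2-oxooctadecyl 2-(diethoxyphosphoryl)propanoate | CC(=O)O[C@@H](C)CCCCCCCCCCCCCCC(=O)COC(=O)C(C)P(=O)(OCC)OCC
F3 | step 6 | lithium enolate of (2S)-16-(4-methyl-5-oxooxolan-3-yl)hexadecan-2-yl acetate | CC(=O)O[C@@H](C)CCCCCCCCCCCCCCC1COC([O-])=C1C.[Li+]
F4 | step 6 | (2S)-16-[4-methyl-5-oxo-4-(phenylselanyl)oxolan-3-yl]hexadecan-2-yl acetate | CC(=O)O[C@@H](C)CCCCCCCCCCCCCCC1COC(=O)C1(C)[Se]c1ccccc1
F5 | step 6 | (2S)-16-[4-methyl-5-oxo-4-(phenylseleninyl)oxolan-3-yl]hexadecan-2-yl acetate | CC(=O)O[C@@H](C)CCCCCCCCCCCCCCC1COC(=O)C1(C)[Se](=O)c1ccccc1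
F6 | step 2 | 3-lithio-1-(trimethylsilyl)propyne | [Li+].[CH2-]C#C[Si](C)(C)C
F7 | step 2 | (15-bromopentadec-1-yn-1-yl)trimethylsilane | C[Si](C)(C)C#CCCCCCCCCCCCCCBr
F8 | step 2 | [15-(trimethylsilyl)pentadec-14-yn-1-yl]magnesium bromide | C[Si](C)(C)C#CCCCCCCCCCCCCC[Mg]Br
F9 | step 2 | (2S)-18-(trimethylsilyl)octadec-17-yn-2-ol | C[C@H](O)CCCCCCCCCCCCCCC#C[Si](C)(C)C
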